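**Retrosynthetic overview**
1. Ester C–O bond: target 18 ⇒ alcohol 15 + O-acetyl-p-coumaric acid 16; 15 ⇒ trans-fused β,γ-unsaturated ketone 14 (equatorial alcohol by dissolving-metal reduction).
2. Key C4–C5 bond (closes ring A): 14 ⇒ silyl enol ether 11. One-electron oxidation turns the enol carbon C5 into an electrophilic α-carbonyl radical (enolonium-type synthon) that attacks the nucleophilic terminal alkene; copper-mediated termination gives the C4=C15 methylidene. The ring fusion is then set by kinetic protonation of the dienolate.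
3. C10 quaternary centre: 11 ⇒ enone 9 by conjugate methyl addition directed by the C7 isopropyl stereocentre.
4. Ring B: 9 ⇒ (S)-cryptone 5 (1,2-addition of a pentenyl Grignard, oxidative 1,3-transposition); 5 ⇒ isovaleraldehyde 1 + methyl vinyl ketone 2 (organocatalytic Michael addition, aldol condensation).
5. Ring order: ring B first (step 2), ring A second (step 6).

Assumption: C1–C15 in the comments are eudesmane locants (C4=C15 methylidene, C5 and C10 ring-fusion carbons, C6 carbinol carbon, C7 isopropyl-bearing carbon; ring A = C1–C5 + C10, ring B = C5–C10); compound names use systematic locants.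

**Route**

Step 1
Reactants: 1 3-methylbutanal; 2 but-3-en-2-one
Product: 3 (2S)-5-oxo-2-(propan-2-yl)hexanal
Conditions: (S)-2-[diphenyl(trimethylsilyloxy)methyl]pyrrolidine (5 mol %), ethyl 3,4-dihydroxybenzoate (20 mol %), neat, 4 °C
Reagents that add atoms: none
Why: Enamine-catalysed asymmetric Michael addition (Jørgensen–Hayashi-type catalyst): the E-enamine of 1 is attacked by 2 on the face opposite the bulky diphenyl(silyloxy)methyl group, which on the standard shielding model sets the isopropyl-bearing stereocentre (future C7) as S.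

Step 2
Reactants: 3 (2S)-5-oxo-2-(propan-2-yl)hexanal
Product: 5 (4S)-4-(propan-2-yl)cyclohex-2-en-1-one, via aldol adduct 4 (not isolated)
Conditions: LiOH (0.2 equiv), i-PrOH, rt
Reagents that add atoms: none
Why: Intramolecular aldol condensation: the methyl-ketone enolate attacks the aldehyde to close ring B and E1cB loss of water gives the conjugated enone, while mild catalytic base leaves the existing stereocentre essentially intact.

Step 3
Reactants: 5 (4S)-4-(propan-2-yl)cyclohex-2-en-1-one; 6 5-bromopent-1-ene
Product: 8 (4S)-1-(pent-4-en-1-yl)-4-(propan-2-yl)cyclohex-2-en-1-ol, via pent-4-en-1-ylmagnesium bromide 7 (not isolated)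
Conditions: 6, Mg, THF, 40 °C; then 5, THF, −78 → 0 °C; aq. NH4Cl
Reagents that add atoms: none
Why: Grignard 1,2-addition: a primary alkylmagnesium halide adds to the carbonyl carbon of the cyclohexenone at low temperature in preference to conjugate addition, and the new carbinol centre needs no control because it is destroyed in step 4.

Step 4
Reactants: 8 (4S)-1-(pent-4-en-1-yl)-4-(propan-2-yl)cyclohex-2-en-1-ol
Product: 9 (6S)-3-(pent-4-en-1-yl)-6-(propan-2-yl)cyclohex-2-en-1-one
Conditions: pyridinium chlorochromate [C5H5NH][CrO3Cl] (2 equiv), Celite, CH2Cl2, rt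
Reagents that add atoms: none
Why: Babler–Dauben oxidative 1,3-transposition: the tertiary allylic alcohol is transposed and oxidised by the chromate reagent to the β-substituted enone, placing the carbonyl (future C6) next to the untouched isopropyl stereocentre.

Step 5
Reactants: 9 (6S)-3-(pent-4-en-1-yl)-6-(propan-2-yl)cyclohex-2-en-1-one
Product: 11 trimethyl{[(3R,6S)-3-methyl-3-(pent-4-en-1-yl)-6-(propan-2-yl)cyclohex-1-en-1-yl]oxy}silane, via bromomagnesium enolate 10 (not isolated)
Conditions: MeMgBr (1.5 equiv), CuBr·SMe2 (10 mol %), Me3SiCl (2 equiv), HMPA (2 equiv), THF, −78 °C; Et3N, cold aq. NaHCO3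
Reagents that add atoms: methylmagnesium bromide, C[Mg]Br; chlorotrimethylsilane, C[Si](C)(C)Cl
Why: Chlorosilane-accelerated copper-catalysed conjugate addition of the Grignard reagent with in situ O-silylation, which fixes the enol ether towards C5; methyl is delivered axially to C10 of the half-chair that keeps the C7 isopropyl group pseudo-equatorial, i.e. cis to isopropyl, setting the quaternary centre as R.

Step 6 (key step)
Reactants: 11 trimethyl{[(3R,6S)-3-methyl-3-(pent-4-en-1-yl)-6-(propan-2-yl)cyclohex-1-en-1-yl]oxy}silane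
Product: 12 (2S,4aR,8aR)-4a-methyl-8-methylidene-2-(propan-2-yl)octahydronaphthalen-1(2H)-one
Conditions: Cu(OTf)2 (2.5 equiv), Cu2O (1.5 equiv), MeCN, 0 °C → rt, 0.01 M
Reagents that add atoms: none
Why: Proposed new method: divalent copper oxidises the silyl enol ether by one electron so that the normally nucleophilic enol carbon C5 becomes an electrophilic α-carbonyl radical (an enolonium-type reversed-polarity synthon), which adds 6-exo-trig to the normally nucleophilic terminal alkene (helped by polarity matching and the gem-disubstituted C10), and the primary C15 radical is trapped by divalent copper and loses the C4 hydrogen by oxidative β-hydride elimination to give the C4=C15 methylidene; the closest known chemistry is the Snider-type oxidative cyclization of unsaturated enol silyl ethers with Cu(OTf)2/Cu2O and the Kochi-type copper-mediated oxidation of primary radicals to terminal alkenes, and the new C5 centre (expected mainly cis-fused from axial bond formation, possibly with some 14) is left uncontrolled because step 7 re-sets it.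

Step 7
Reactants: 12 (2S,4aR,8aR)-4a-methyl-8-methylidene-2-(propan-2-yl)octahydronaphthalen-1(2H)-one
Product: 14 (2S,4aR,8aS)-4a-methyl-8-methylidene-2-(propan-2-yl)octahydronaphthalen-1(2H)-one, via potassium dienolate 13 (not isolated)
Conditions: KOt-Bu (3 equiv), THF, −78 → 0 °C; inverse quench into 10% aq. AcOH, 0 °C
Reagents that add atoms: none
Why: Kinetic protonation of an extended dienolate (the logic of the classical enone deconjugation): the doubly activated C5–H (α to the ketone and allylic) is removed selectively, both C5 epimers converge on dienolate 13, and irreversible protonation occurs at the α-carbon C5 rather than at C15 and from the face anti to the pseudo-axial C10 methyl group, giving the trans-fused ketone with the methylidene intact and C7 untouched.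

Step 8
Reactants: 14 (2S,4aR,8aS)-4a-methyl-8-methylidene-2-(propan-2-yl)octahydronaphthalen-1(2H)-one
Product: 15 (1S,2S,4aR,8aS)-4a-methyl-8-methylidene-2-(propan-2-yl)decahydronaphthalen-1-ol
Conditions: Li (6 equiv), NH3(l)/THF, EtOH (3 equiv), −78 °C, 15 min; solid NH4Cl
Reagents that add atoms: none
Why: Dissolving-metal ketone reduction: the ketyl/carbanion intermediate is protonated to give the thermodynamically preferred equatorial alcohol (1S), whereas hydride reagents would be steered by the syn-axial angular methyl group to the axial epimer, and the isolated 1,1-disubstituted alkene is inert to Li/NH3.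

Step 9
Reactants: 15 (1S,2S,4aR,8aS)-4a-methyl-8-methylidene-2-(propan-2-yl)decahydronaphthalen-1-ol; 16 (2E)-3-[4-(acetyloxy)phenyl]prop-2-enoic acid
Product: 18 (1S,2S,4aR,8aS)-4a-methyl-8-methylidene-2-(propan-2-yl)decahydronaphthalen-1-yl (2E)-3-(4-hydroxyphenyl)prop-2-enoate, via acetate-protected ester 17 (not isolated)
Conditions: 16 (2 equiv), DCC (2.2 equiv), DMAP (0.5 equiv), CH2Cl2, rt; then pyrrolidine (5 equiv), rt, 30 min
Reagents that add atoms: none
Why: Steglich esterification (acylation on oxygen, so C6 keeps its configuration) followed by chemoselective aminolysis of the aryl acetate by pyrrolidine, which is far faster than attack on the hindered alkyl cinnamate or conjugate addition to it.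

**Compound list**
1 | 3-methylbutanal (isovaleraldehyde) | CC(C)CC=O | starting material
2 | but-3-en-2-one (methyl vinyl ketone) | CC(=O)C=C | starting material
3 | (2S)-5-oxo-2-(propan-2-yl)hexanal | O=C[C@H](C(C)C)CCC(C)=O | intermediate
4 | (4S)-3-hydroxy-4-(propan-2-yl)cyclohexan-1-one (aldol adduct, both C3 epimers) | O=C1CC(O)[C@H](C(C)C)CC1 | intermediate (not isolated)
5 | (4S)-4-(propan-2-yl)cyclohex-2-en-1-one ((S)-cryptone) | O=C1C=C[C@H](C(C)C)CC1 | intermediate
6 | 5-bromopent-1-ene | C=CCCCBr | starting material
7 | pent-4-en-1-ylmagnesium bromide | C=CCCC[Mg]Br | intermediate (not isolated)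
8 | (4S)-1-(pent-4-en-1-yl)-4-(propan-2-yl)cyclohex-2-en-1-ol (both C1 epimers) | OC1(CCCC=C)C=C[C@H](C(C)C)CC1 | intermediate
9 | (6S)-3-(pent-4-en-1-yl)-6-(propan-2-yl)cyclohex-2-en-1-one | O=C1C=C(CCCC=C)CC[C@H]1C(C)C | intermediate
10 | bromomagnesium (3R,6S)-3-methyl-3-(pent-4-en-1-yl)-6-(propan-2-yl)cyclohex-1-en-1-olate | C=CCCC[C@]1(C)CC[C@@H](C(C)C)C(O[Mg]Br)=C1 | intermediate (not isolated)
11 | trimethyl{[(3R,6S)-3-methyl-3-(pent-4-en-1-yl)-6-(propan-2-yl)cyclohex-1-en-1-yl]oxy}silane | C=CCCC[C@]1(C)CC[C@@H](C(C)C)C(O[Si](C)(C)C)=C1 | intermediate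
12 | (2S,4aR,8aR)-4a-methyl-8-methylidene-2-(propan-2-yl)octahydronaphthalen-1(2H)-one (cis-fused) | C=C1CCC[C@]2(C)CC[C@@H](C(C)C)C(=O)[C@H]12 | intermediate
13 | potassium (2S,4aR)-4a-methyl-8-methylidene-2-(propan-2-yl)-2,3,4,4a,5,6,7,8-octahydronaphthalen-1-olate | C=C1CCC[C@]2(C)CC[C@@H](C(C)C)C([O-])=C12.[K+] | intermediate (not isolated)
14 | (2S,4aR,8aS)-4a-methyl-8-methylidene-2-(propan-2-yl)octahydronaphthalen-1(2H)-one (trans-fused) | C=C1CCC[C@]2(C)CC[C@@H](C(C)C)C(=O)[C@@H]12 | intermediate
15 | (1S,2S,4aR,8aS)-4a-methyl-8-methylidene-2-(propan-2-yl)decahydronaphthalen-1-ol | C=C1CCC[C@]2(C)CC[C@@H](C(C)C)[C@H](O)[C@@H]12 | intermediate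
16 | (2E)-3-[4-(acetyloxy)phenyl]prop-2-enoic acid | CC(=O)Oc1ccc(/C=C/C(=O)O)cc1 | starting material
17 | (1S,2S,4aR,8aS)-4a-methyl-8-methylidene-2-(propan-2-yl)decahydronaphthalen-1-yl (2E)-3-[4-(acetyloxy)phenyl]prop-2-enoate | C=C1CCC[C@]2(C)CC[C@@H](C(C)C)[C@H](OC(=O)/C=C/c3ccc(OC(C)=O)cc3)[C@@H]12 | intermediate (not isolated)
18 | (1S,2S,4aR,8aS)-4a-methyl-8-methylidene-2-(propan-2-yl)decahydronaphthalen-1-yl (2E)-3-(4-hydroxyphenyl)prop-2-enoate | C=C1CCC[C@]2(C)CC[C@@H](C(C)C)[C@H](OC(=O)/C=C/c3ccc(O)cc3)[C@@H]12 | target

**Step count**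
Total: 9 steps. Longest linear sequence: 9 steps (1 + 2 → 18).

**Three steps most likely to fail, with fallbacks**

Step 6 (oxidative cyclization). The α-carbonyl radical may close 7-endo, dimerise to the 1,4-diketone, or the enol ether may simply be desilylated. The fallback sets out from enone 9 and keeps C5 as the electrophilic partner in another guise. Iodination (I2, pyridine, CH2Cl2, rt) gives (6S)-2-iodo-3-(pent-4-en-1-yl)-6-(propan-2-yl)cyclohex-2-en-1-one F1, in which the C5–I bond makes the enone α-carbon an α-acylvinyl cation equivalent. A 6-exo-trig Heck cyclization (Pd(OAc)2 10 mol %, PPh3, Ag2CO3, MeCN, 80 °C) onto the terminal alkene, with β-hydride elimination from C4, gives the cross-conjugated dienone (2S)-8-methylidene-2-(propan-2-yl)-3,4,5,6,7,8-hexahydronaphthalen-1(2H)-one F2. Me2CuLi (Et2O, −78 → −20 °C) then adds to C10 cis to the isopropyl group to give lithium (2S,4aR)-4a-methyl-8-methylidene-2-(propan-2-yl)-2,3,4,4a,5,6,7,8-octahydronaphthalen-1-olate F3. Inverse quench into cold aqueous AcOH protonates C5 anti to the new methyl group and the route is rejoined at 14 (10–13 are bypassed).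

Step 7 (resetting C5). The quench may protonate the wrong face, protonate C15 to give the conjugated enone, or the base may touch C7. The fallback sets out from 12 and replaces substrate control by reagent control on an isolable intermediate. Soft enolisation (Me3SiOTf, Et3N, CH2Cl2, 0 °C) gives trimethyl{[(2S,4aR)-4a-methyl-8-methylidene-2-(propan-2-yl)-2,3,4,4a,5,6,7,8-octahydronaphthalen-1-yl]oxy}silane F4. This is protonated at C5 with the chiral Lewis-acid-assisted Brønsted acid SnCl4·BINOL (toluene, −78 °C; the BINOL antipode matched to the substrate is chosen by trial), and the route is rejoined at 14.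

Step 8 (equatorial alcohol). The dissolving-metal reduction may give epimer mixtures or be accompanied by base-induced alkene migration. The fallback sets out from 14 and fixes C6 by inversion instead of thermodynamic reduction. LiBH(s-Bu)3 (THF, −78 °C) attacks from the face away from the angular methyl group and gives the axial alcohol (1R,2S,4aR,8aS)-4a-methyl-8-methylidene-2-(propan-2-yl)decahydronaphthalen-1-ol F5. Mitsunobu esterification with 16 (PPh3, DIAD, toluene, 0 °C → rt) then proceeds with inversion at C6 and rejoins the route at 17, which is deacetylated with pyrrolidine as in step 9.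

**Further compounds**
F1 | step 6 | (6S)-2-iodo-3-(pent-4-en-1-yl)-6-(propan-2-yl)cyclohex-2-en-1-one | O=C1C(I)=C(CCCC=C)CC[C@H]1C(C)C
F2 | step 6 | (2S)-8-methylidene-2-(propan-2-yl)-3,4,5,6,7,8-hexahydronaphthalen-1(2H)-one | O=C1[C@H](C(C)C)CCC2=C1C(=C)CCC2
F3 | step 6 | lithium (2S,4aR)-4a-methyl-8-methylidene-2-(propan-2-yl)-2,3,4,4a,5,6,7,8-octahydronaphthalen-1-olate | C=C1CCC[C@]2(C)CC[C@@H](C(C)C)C([O-])=C12.[Li+]
F4 | step 7 | trimethyl{[(2S,4aR)-4a-methyl-8-methylidene-2-(propan-2-yl)-2,3,4,4a,5,6,7,8-octahydronaphthalen-1-yl]oxy}silane | C=C1CCC[C@]2(C)CC[C@@H](C(C)C)C(O[Si](C)(C)C)=C12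
F5 | step 8 | (1R,2S,4aR,8aS)-4a-methyl-8-methylidene-2-(propan-2-yl)decahydronaphthalen-1-ol | C=C1CCC[C@]2(C)CC[C@@H](C(C)C)[C@@H](O)[C@@H]12
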